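**Retrosynthetic overview**
- Target 19 is reached from the tris-MOM flavone 16 by MOM removal and, before that, an enantioselective 1,4-reduction of C2=C3 that sets C2, the only stereocentre.
- The strategy rests on ring C: C4 is a single carbonyl carbon bonded to C4a (ring A) and C3, and O1 sits on C8a ortho to it. Ring C therefore divides into an ortho-iodophenol (C4a–I, C8a–OH), carbon monoxide (C4) and an arylacetylene (C3≡C2 carrying ring B).
- Key disconnection: C4a–C4, C4–C3 and O1–C2 are formed in one Pd-catalysed carbonylative annulation of 9, 13 and 12. Ring C is the only ring formed; rings A and B are bought as 2-methylresorcinol and 4-hydroxybenzaldehyde.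
- Iodophenol 9 comes from 2-methylresorcinol: bis-MOM protection, Ir C–H borylation/oxidation para to the methyl group (future O1), O-(1,1-dimethylallyl)ation and Claisen rearrangement (C8 prenyl), then iodination of the last ring C–H (future C4a).
- Alkyne 12 comes from 4-hydroxybenzaldehyde by MOM protection and one-carbon homologation.

Key step: step 9

Assumption: the sense of induction of the copper hydride catalyst on flavone 16 is taken by analogy with β,β-disubstituted cyclic enones. The route is written with (S)-DTBM-SEGPHOS; the mirror-image ligand is to be used if a test reduction delivers the 2R series.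

Step 1
Reactants: 1 2-methylresorcinol
Product: 2 1,3-bis(methoxymethoxy)-2-methylbenzene
Conditions: NaH, MOMCl, DMF, 0 °C → rt
Reagents that add atoms: chloromethyl methyl ether, COCCl
Why: Double Williamson-type O-alkylation of the bis-phenoxide with the reactive α-chloro ether gives the bis-MOM acetal, which masks O5 and O7 until the last step and is stable to the base, heat and metal catalysis that follow.

Step 2
Reactants: 2 1,3-bis(methoxymethoxy)-2-methylbenzene
Product: 4 3,5-bis(methoxymethoxy)-4-methylphenol, via arylboronic pinacol ester 3 (not isolated)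
Conditions: [Ir(OMe)(cod)]2 (1.5 mol%), dtbpy (3 mol%), B2pin2, THF, 80 °C; then 30% H2O2, aq NaOH, 0 °C
Reagents that add atoms: bis(pinacolato)diboron, CC1(C)OB(OC1(C)C)B1OC(C)(C)C(C)(C)O1 (boron of 3); hydrogen peroxide, OO (oxygen of 4)
Why: Iridium-catalysed aromatic C–H borylation is sterically controlled and should select the only ring C–H without an ortho substituent (para to the methyl group), and oxidation of the C–B bond then gives the phenol that becomes O1, already differentiated from the two MOM-protected oxygens.

Step 3
Reactants: 5 2-methylbut-3-en-2-ol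
Product: 6 methyl 2-methylbut-3-en-2-yl carbonate
Conditions: n-BuLi, THF, −78 °C; ClCO2Me, −78 °C → rt
Reagents that add atoms: methyl chloroformate, COC(Cl)=O
Why: Acylation of the lithium alkoxide of the tertiary allylic alcohol with the chloroformate gives the mixed carbonate needed as π-allyl precursor.

Step 4
Reactants: 4 3,5-bis(methoxymethoxy)-4-methylphenol; 6 methyl 2-methylbut-3-en-2-yl carbonate
Product: 7 1,3-bis(methoxymethoxy)-2-methyl-5-[(2-methylbut-3-en-2-yl)oxy]benzene
Conditions: Pd(PPh3)4 (2 mol%), THF, 0 °C → rt
Reagents that add atoms: none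
Why: Decarboxylative Tsuji–Trost O-allylation, in which ionisation of 6 gives a 1,1-dimethyl-π-allyl palladium complex and methoxide, and the phenoxide formed from 4 attacks the more substituted allyl terminus under kinetic control at low temperature to give the tertiary (reverse-prenyl) aryl ether.

Step 5
Reactants: 7 1,3-bis(methoxymethoxy)-2-methyl-5-[(2-methylbut-3-en-2-yl)oxy]benzene
Product: 8 3,5-bis(methoxymethoxy)-4-methyl-2-(3-methylbut-2-enyl)phenol
Conditions: PhMe, 120 °C (sealed tube)
Reagents that add atoms: none
Why: Aromatic Claisen rearrangement ([3,3]-sigmatropic shift, then tautomerisation) delivers the allyl unit to an ortho carbon as a 3-methylbut-2-enyl group; the two ortho positions are equivalent and the para position is blocked by the methyl group, so a single prenylphenol should result.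

Step 6
Reactants: 8 3,5-bis(methoxymethoxy)-4-methyl-2-(3-methylbut-2-enyl)phenol
Product: 9 2-iodo-3,5-bis(methoxymethoxy)-4-methyl-6-(3-methylbut-2-enyl)phenol
Conditions: I2 (1.0 equiv), morpholine (2.2 equiv), CH2Cl2, 0 °C
Reagents that add atoms: iodine, II
Why: Electrophilic aromatic iodination at the only remaining ring C–H, which is ortho to the free OH and activated by three oxygen substituents, should outpace attack on the trisubstituted alkene when the mild N-iodomorpholinium species and exactly one equivalent of iodine are used at 0 °C.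

Step 7
Reactants: 10 4-hydroxybenzaldehyde
Product: 11 4-(methoxymethoxy)benzaldehyde
Conditions: NaH, MOMCl, THF/DMF, 0 °C → rt
Reagents that add atoms: chloromethyl methyl ether, COCCl
Why: O-Alkylation of the phenoxide with MOMCl gives the MOM ether, matching the protecting groups of ring A so that all three can be removed together.

Step 8
Reactants: 11 4-(methoxymethoxy)benzaldehyde
Product: 12 1-ethynyl-4-(methoxymethoxy)benzene
Conditions: Ohira–Bestmann reagent, K2CO3, MeOH, rt
Reagents that add atoms: dimethyl (1-diazo-2-oxopropyl)phosphonate, CC(=O)C(=[N+]=[N-])P(=O)(OC)OC (supplies the terminal alkyne carbon)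
Why: Seyferth–Gilbert homologation, in which methanolysis releases the diazomethylphosphonate anion, which adds to the aldehyde and loses dimethyl phosphate and nitrogen, and the alkylidene carbene rearranges by 1,2-hydrogen shift to the terminal alkyne under mild base that leaves the MOM ether intact.

Step 9
Reactants: 9 2-iodo-3,5-bis(methoxymethoxy)-4-methyl-6-(3-methylbut-2-enyl)phenol; 12 1-ethynyl-4-(methoxymethoxy)benzene; 13 carbon monoxide
Product: 16 5,7-bis(methoxymethoxy)-2-[4-(methoxymethoxy)phenyl]-6-methyl-8-(3-methylbut-2-enyl)-4H-chromen-4-one, via ortho-hydroxyaryl ynone 14 (not isolated), via diethylamino enone 15 (not isolated)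
Conditions: PdCl2(dppf) (5 mol%), CO (20 bar), Et2NH, 120 °C
Reagents that add atoms: diethylamine, CCNCC (held only in intermediate 15; all atoms of 16 come from 9, 12 and 13)
Why: Oxidative addition of Pd(0) into the C–I bond of 9 and CO insertion give an aroyl–Pd(II) species, which takes up the amine-activated terminal alkyne 12 and reductively eliminates to ynone 14, forming C4a–C4 and C4–C3. Diethylamine adds to the β-carbon of the ynone to give enaminone 15, and the ortho phenol then displaces the amine at that carbon, so ring C closes by O1–C2 bond formation in a 6-endo sense (addition–elimination, formally 6-endo-dig on the ynone) to give pyranone 16. The closest known reaction is the Pd-catalysed carbonylative annulation of 2-iodophenols with terminal arylacetylenes to flavones in a secondary amine. No stereocentre is formed. The step needs CO insertion to beat direct alkyne coupling (helped by CO pressure, the electron-rich hindered aryl–Pd and the absence of copper) and 6-endo to beat 5-exo closure (helped by the enaminone pathway that Et2NH opens). The O-regiochemistry is secured because the oxygen lying between the iodine-bearing and the prenyl-bearing carbon is the only free phenol, O5 and O7 being MOM ethers.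

Step 10
Reactants: 16 5,7-bis(methoxymethoxy)-2-[4-(methoxymethoxy)phenyl]-6-methyl-8-(3-methylbut-2-enyl)-4H-chromen-4-one
Product: 18 (2S)-5,7-bis(methoxymethoxy)-2-[4-(methoxymethoxy)phenyl]-6-methyl-8-(3-methylbut-2-enyl)-2,3-dihydro-4H-chromen-4-one, via silyl enol ether 17 (not isolated)
Conditions: Cu(OAc)2 (5 mol%), (S)-DTBM-SEGPHOS (5.5 mol%), (EtO)2MeSiH, PhMe, 0 °C → rt; then pH 5 acetate buffer, THF, 0 °C
Reagents that add atoms: diethoxy(methyl)silane, CCO[SiH](C)OCC (silicon held only in intermediate 17)
Why: Copper hydride-catalysed asymmetric conjugate reduction (1,4-hydrosilylation) of the chromone C2=C3 bond, in which the bisphosphine-ligated Cu–H should deliver hydride to the Re face of C2 under ligand control to set the (2S) centre, the copper enolate is trapped by the silane as silyl enol ether 17 (which blocks over-reduction of the ketone and β-elimination of the O1 phenoxide), the isolated prenyl alkene is inert to Cu–H, and buffered hydrolysis releases the ketone without exposing the flavanone to base.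

Step 11
Reactants: 18 (2S)-5,7-bis(methoxymethoxy)-2-[4-(methoxymethoxy)phenyl]-6-methyl-8-(3-methylbut-2-enyl)-2,3-dihydro-4H-chromen-4-one
Product: 19 (2S)-5,7-dihydroxy-2-(4-hydroxyphenyl)-6-methyl-8-(3-methylbut-2-enyl)-2,3-dihydro-4H-chromen-4-one (6-methyl-8-prenylnaringenin)
Conditions: HCl (ca. 1.5 M in MeOH), 0 °C → rt
Reagents that add atoms: none
Why: Acid-catalysed acetal exchange with methanol removes the three MOM groups as dimethoxymethane; at or below room temperature and without base the C2 centre should not epimerise through retro-oxa-Michael opening, and addition of the neighbouring 7-OH to the prenyl alkene should stay slow.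

**Compound list**
1 | 2-methylresorcinol | Cc1c(O)cccc1O | starting material
2 | 1,3-bis(methoxymethoxy)-2-methylbenzene | Cc1c(OCOC)cccc1OCOC | intermediate
3 | 2-[3,5-bis(methoxymethoxy)-4-methylphenyl]-4,4,5,5-tetramethyl-1,3,2-dioxaborolane | Cc1c(OCOC)cc(B2OC(C)(C)C(C)(C)O2)cc1OCOC | intermediate (not isolated)
4 | 3,5-bis(methoxymethoxy)-4-methylphenol | Cc1c(OCOC)cc(O)cc1OCOC | intermediate
5 | 2-methylbut-3-en-2-ol | C=CC(C)(C)O | starting material
6 | methyl 2-methylbut-3-en-2-yl carbonate | C=CC(C)(C)OC(=O)OC | intermediate
7 | 1,3-bis(methoxymethoxy)-2-methyl-5-[(2-methylbut-3-en-2-yl)oxy]benzene | C=CC(C)(C)Oc1cc(OCOC)c(C)c(OCOC)c1 | intermediate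
8 | 3,5-bis(methoxymethoxy)-4-methyl-2-(3-methylbut-2-enyl)phenol | CC(C)=CCc1c(O)cc(OCOC)c(C)c1OCOC | intermediate
9 | 2-iodo-3,5-bis(methoxymethoxy)-4-methyl-6-(3-methylbut-2-enyl)phenol | CC(C)=CCc1c(O)c(I)c(OCOC)c(C)c1OCOC | intermediate
10 | 4-hydroxybenzaldehyde | O=Cc1ccc(O)cc1 | starting material
11 | 4-(methoxymethoxy)benzaldehyde | O=Cc1ccc(OCOC)cc1 | intermediate
12 | 1-ethynyl-4-(methoxymethoxy)benzene | C#Cc1ccc(OCOC)cc1 | intermediate
13 | carbon monoxide | [C-]#[O+] | starting material
14 | 1-[2-hydroxy-4,6-bis(methoxymethoxy)-5-methyl-3-(3-methylbut-2-enyl)phenyl]-3-[4-(methoxymethoxy)phenyl]prop-2-yn-1-one | CC(C)=CCc1c(O)c(C(=O)C#Cc2ccc(OCOC)cc2)c(OCOC)c(C)c1OCOC | intermediate (not isolated)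
15 | 3-(diethylamino)-1-[2-hydroxy-4,6-bis(methoxymethoxy)-5-methyl-3-(3-methylbut-2-enyl)phenyl]-3-[4-(methoxymethoxy)phenyl]prop-2-en-1-one (alkene geometry not defined) | CC(C)=CCc1c(O)c(C(=O)C=C(N(CC)CC)c2ccc(OCOC)cc2)c(OCOC)c(C)c1OCOC | intermediate (not isolated)
16 | 5,7-bis(methoxymethoxy)-2-[4-(methoxymethoxy)phenyl]-6-methyl-8-(3-methylbut-2-enyl)-4H-chromen-4-one | CC(C)=CCc1c(OCOC)c(C)c(OCOC)c2c1OC(c1ccc(OCOC)cc1)=CC2=O | intermediate
17 | (2S)-4-{[diethoxy(methyl)silyl]oxy}-5,7-bis(methoxymethoxy)-2-[4-(methoxymethoxy)phenyl]-6-methyl-8-(3-methylbut-2-enyl)-2H-chromene | CC(C)=CCc1c(OCOC)c(C)c(OCOC)c2c1O[C@H](c1ccc(OCOC)cc1)C=C2O[Si](C)(OCC)OCC | intermediate (not isolated)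
18 | (2S)-5,7-bis(methoxymethoxy)-2-[4-(methoxymethoxy)phenyl]-6-methyl-8-(3-methylbut-2-enyl)-2,3-dihydro-4H-chromen-4-one | CC(C)=CCc1c(OCOC)c(C)c(OCOC)c2c1O[C@H](c1ccc(OCOC)cc1)CC2=O | intermediate
19 | (2S)-5,7-dihydroxy-2-(4-hydroxyphenyl)-6-methyl-8-(3-methylbut-2-enyl)-2,3-dihydro-4H-chromen-4-one (6-methyl-8-prenylnaringenin) | CC(C)=CCc1c(O)c(C)c(O)c2c1O[C@H](c1ccc(O)cc1)CC2=O | target

**Step count**
Total: 11 steps. Longest linear sequence: 8 steps (1, 2, 4, 5, 6, 9, 10, 11).

**Steps most likely to fail**

1. Step 10. The hindered, electron-rich vinylogous ester may take up hydride slowly, the catalyst may discriminate the two faces of C2 poorly, and the copper enolate may open by loss of the O1 phenoxide before silyl transfer, which would erode the enantiomeric purity. The fallback sets out from flavone 16 and gives up catalyst control of C2. Non-selective conjugate reduction with L-Selectride (THF, −78 °C, cold AcOH quench; any ring-opened chalcone recyclised with NaOAc in EtOH) should give racemic 5,7-bis(methoxymethoxy)-2-[4-(methoxymethoxy)phenyl]-6-methyl-8-(3-methylbut-2-enyl)chroman-4-one F1. Kinetic resolution by Noyori-type asymmetric transfer hydrogenation (Cp*RhCl(TsDPEN), HCO2H/Et3N, EtOAc, rt, the catalyst enantiomer chosen so that the 2R ketone reacts fast) should reduce the 2R half to (2R,4R)-5,7-bis(methoxymethoxy)-2-[4-(methoxymethoxy)phenyl]-6-methyl-8-(3-methylbut-2-enyl)chroman-4-ol F2 and leave the 2S ketone. The recovered ketone is 18, where the route is rejoined; at most half of the material is carried on.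

2. Step 9. Oxidative addition at the C–I bond flanked by two oxygen substituents may be slow, coupling with the alkyne may occur without CO uptake and lead on to a benzofuran, the aroyl–palladium species may be captured by the amine, or closure may go 5-exo. The fallback sets out from 9 and 12 and forms the C4a–C4 bond by organolithium acylation instead of carbonylation. Alkyne 12 is deprotonated (n-BuLi, THF, −78 °C) and acylated with N-methoxy-N-methylcarbamoyl chloride to N-methoxy-N-methyl-3-[4-(methoxymethoxy)phenyl]prop-2-ynamide F3. Iodophenol 9 is treated with n-BuLi (2.1 equiv, THF, −78 °C; O–H deprotonation, then iodine–lithium exchange) to give lithium 2-lithio-3,5-bis(methoxymethoxy)-4-methyl-6-(3-methylbut-2-enyl)phenoxide F4, which adds to F3 to give ynone 14 after work-up, here as an isolated compound. Treatment of 14 with Et2NH in EtOH (rt → 60 °C) should close ring C through 15 and rejoin the route at 16.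

3. Step 6. The iodinating agent may attack the prenyl double bond, with capture of the iodonium ion by the neighbouring phenol oxygen (iodoetherification), instead of the ring carbon. The fallback sets out from phenol 4 and introduces iodine before the alkene exists. Mono-iodination (NIS, 1.0 equiv, MeCN, −20 °C) should give 2-iodo-3,5-bis(methoxymethoxy)-4-methylphenol F5. O-Allylation with carbonate 6 (Pd(PPh3)4, THF, 0 °C, where ionisation of the allylic carbonate should be faster than insertion into the hindered aryl iodide) gives 2-iodo-3,5-bis(methoxymethoxy)-4-methyl-1-[(2-methylbut-3-en-2-yl)oxy]benzene F6. Claisen rearrangement (PhMe, 120 °C) can only end at the one free ortho carbon and rejoins the route at 9.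

**Further compounds**
F1 | step 10 | racemic 5,7-bis(methoxymethoxy)-2-[4-(methoxymethoxy)phenyl]-6-methyl-8-(3-methylbut-2-enyl)chroman-4-one | CC(C)=CCc1c(OCOC)c(C)c(OCOC)c2c1OC(c1ccc(OCOC)cc1)CC2=O
F2 | step 10 | (2R,4R)-5,7-bis(methoxymethoxy)-2-[4-(methoxymethoxy)phenyl]-6-methyl-8-(3-methylbut-2-enyl)chroman-4-ol | CC(C)=CCc1c(OCOC)c(C)c(OCOC)c2c1O[C@@H](c1ccc(OCOC)cc1)C[C@H]2O
F3 | step 9 | N-methoxy-N-methyl-3-[4-(methoxymethoxy)phenyl]prop-2-ynamide | CON(C)C(=O)C#Cc1ccc(OCOC)cc1
F4 | step 9 | lithium 2-lithio-3,5-bis(methoxymethoxy)-4-methyl-6-(3-methylbut-2-enyl)phenoxide | CC(C)=CCc1c(O[Li])c([Li])c(OCOC)c(C)c1OCOC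
F5 | step 6 | 2-iodo-3,5-bis(methoxymethoxy)-4-methylphenol | Cc1c(OCOC)cc(O)c(I)c1OCOC
F6 | step 6 | 2-iodo-3,5-bis(methoxymethoxy)-4-methyl-1-[(2-methylbut-3-en-2-yl)oxy]benzene | C=CC(C)(C)Oc1cc(OCOC)c(C)c(OCOC)c1I
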